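**Retrosynthetic overview**
1. Target ⇒ its 15-deoxo precursor (isopropenyl on C13); the enal is made last by allylic oxidation.
2. δ-Lactone (C20–O–C7) and oxa-bridge (C6–O–C3) ⇒ closed together in one flask from a ring A enone / ring C thioester: C10 hydroxymethylation → lactonisation → C–Si oxidation → oxa-Michael. This also sets spiro C10 and C3.
3. C8(OH)–C7 ⇒ equatorial addition of a carboxyl-anion equivalent to a C8 ketone; C13 (and C9 by equilibration) ⇒ Rh/BINAP isopropenyl conjugate addition to a ring C enone.
4. C9–C10 bond ⇒ silicon-tethered oxidative cross-coupling of the dienolates of two cyclohexenones.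
5. C5 ⇒ Cu-catalysed enantioselective addition of a silylmethyl (masked hydroxymethyl) Grignard to 4,4-dimethylcyclohexadienone. Ring order: carbocycles A and C are bought as enones, then lactone, then oxa-bridge.

Labels (one assumption): atoms are numbered as in the ent-kaurane skeleton (ring A = C1(=O), C2, C3(O), C4(Me2), C5, C10; ether C6–O–C3; lactone C10–C20–O–C7(=O)–C8(OH)–C9; ring C = C8, C9, C11–C14; C15(HO)–C16(=C17) on C13). CIP letters quoted for an intermediate are those of that intermediate and may change without any change of geometry.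

**Step 1**
Reactants: 1 4,4-dimethylcyclohex-2-en-1-one
Product: 2 4,4-dimethylcyclohexa-2,5-dien-1-one
Conditions: DDQ (1.5 equiv), dioxane, reflux
Reagents that add atoms: none
Why: DDQ dehydrogenation of the enone (hydride abstraction from the enol form) can only desaturate C5–C6 because C4 is quaternary, giving the symmetric cross-conjugated dienone with no stereocentre.

**Step 2**
Reactants: 2 4,4-dimethylcyclohexa-2,5-dien-1-one; 3 (chloromethyl)pentamethyldisiloxane
Product: 5 (R)-4,4-dimethyl-5-[(pentamethyldisiloxanyl)methyl]cyclohex-2-en-1-one, via [(pentamethyldisiloxanyl)methyl]magnesium chloride 4 (not isolated)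
Conditions: 3, Mg, THF, 40 °C; then copper thiophene-2-carboxylate (5 mol %), (S,R,R)-BINOL bis(1-phenylethyl)amine phosphoramidite (10 mol %), Et2O, −78 °C, slow addition to 2; H2O
Reagents that add atoms: none
Why: Proposed new method: a monovalent copper–phosphoramidite complex should transfer the silylmethyl group to one enantiotopic face of a β-carbon of the symmetric dienone (π-complex, trivalent-copper enolate, reductive elimination), setting C5 under ligand control (antipodal ligand if the sense proves opposite), while the product stays as a cross-conjugated magnesium enolate so no second addition occurs and the C–Si bond keeps the future C6 hydroxyl masked; the closest known reactions are the copper–phosphoramidite asymmetric conjugate addition of dialkylzincs to this same dienone, copper-catalysed asymmetric Grignard additions to cyclohexenones, and the racemic copper-catalysed addition of (silylmethyl)magnesium chlorides (Tamao hydroxymethyl-anion equivalents) to enones.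

**Step 3**
Reactants: 6 cyclohex-2-en-1-one; 7 dichlorodiisopropylsilane
Product: 8 chloro(cyclohexa-1,5-dien-1-yloxy)diisopropylsilane
Conditions: LiN(i-Pr)2, THF, −78 °C; inverse addition to 7 (3 equiv), −78 °C → rt; filtration, distillation
Reagents that add atoms: none
Why: Kinetic α′-deprotonation of cyclohexenone gives the cross-conjugated lithium dienolate, which is O-silylated once by excess dichlorosilane (enolate O-silylation), leaving one Si–Cl for the second enolate.

**Step 4**
Reactants: 5 (R)-4,4-dimethyl-5-[(pentamethyldisiloxanyl)methyl]cyclohex-2-en-1-one; 8 chloro(cyclohexa-1,5-dien-1-yloxy)diisopropylsilane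
Product: 10 (5R)-4,4-dimethyl-6-(2-oxocyclohex-3-en-1-yl)-5-[(pentamethyldisiloxanyl)methyl]cyclohex-2-en-1-one (mixture of C9/C10 epimers), via silyl bis-enol ether 9 (not isolated)
Conditions: LiN(i-Pr)2, THF, −78 °C; 8, −78 °C → rt; evaporate; (NH4)2Ce(NO3)6 (2.2 equiv), NaHCO3 (4.4 equiv), MeCN, −10 °C
Reagents that add atoms: none
Why: Silicon-tethered oxidative enolate heterocoupling (Thomson type): 5 can only enolise at C10, its enolate is O-silylated by 8, and one-electron oxidation of the unsymmetrical bis-enol ether by tetravalent cerium gives a radical cation that closes through a seven-membered transition state to join C10 to C9 in the cross sense only; both new centres are epimerisable and are fixed in steps 5 and 7.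

**Step 5**
Reactants: 10 (5R)-bis-enone diketone; 11 4,4,5,5-tetramethyl-2-(prop-1-en-2-yl)-1,3,2-dioxaborolane
Product: 12 (5R,9S,13R)-4,4-dimethyl-6-[2-oxo-4-(prop-1-en-2-yl)cyclohexyl]-5-[(pentamethyldisiloxanyl)methyl]cyclohex-2-en-1-one (C10 epimers)
Conditions: [Rh(cod)Cl]2 (2.5 mol %), (R)-BINAP (6 mol %), 11 (2 equiv), KOH (0.2 equiv), dioxane/H2O 10:1, 50 °C; then DBU (0.2 equiv), rt
Reagents that add atoms: none
Why: Hayashi–Miyaura rhodium/BINAP asymmetric conjugate addition attacks only the unhindered ring C enone (the ring A β-carbon is neopentyl), (R)-BINAP sets C13 as R under catalyst control by analogy with (S)-BINAP giving (S)-3-alkenylcyclohexanones, and base then equilibrates the α-carbon C9 to the trans-2,5-diequatorial (9S) ketone.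

**Step 6**
Reactants: 12 (5R,9S,13R)-diketone; 13 tris(methylthio)methane
Product: 16 S-methyl (5R,8S,9S,13R)-8-hydroxy-7-thioate (ring C C8 bears axial OH and equatorial C(=O)SMe; C10 epimers), via tris(methylthio)methyllithium 14 (not isolated), via orthothioester carbinol 15 (not isolated)
Conditions: 13, n-BuLi, THF, −78 °C; 12, −78 °C, 2 h; H2O; then MeI (10 equiv), CaCO3, MeCN/H2O 4:1, 40 °C
Reagents that add atoms: water, O
Why: Seebach carboxyl-anion addition: the bulky LiC(SMe)3 adds 1,2 to the saturated C8 ketone (more accessible than the flanked enone carbonyl) from the equatorial direction, trans to the equatorial C9 substituent, giving the axial tertiary alcohol (8S), and alkylative hydrolysis of the orthothioester (S-methylation, loss of Me2S, water capture) leaves the S-methyl thioester.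

**Step 7**
Reactants: 16 S-methyl α-hydroxy thioester
Product: 19 15-deoxo precursor of the target (C15 = CH3; 3S,5S,8S,9S,10R,13R), via silyl lactone 17 (not isolated), via hydroxy enone lactone 18 (not isolated)
Conditions: LiN(i-Pr)2 (2.3 equiv), THF, −78 → −40 °C; CH2O (gas, from cracked paraformaldehyde), −78 → 0 °C; then MeOH, KF, KHCO3, 30% H2O2, 0 → 40 °C, same flask
Reagents that add atoms: formaldehyde, C=O; hydrogen peroxide, OO
Why: One-flask aldol–lactonisation–Tamao oxidation–oxa-Michael sequence: the dianion (C8 alkoxide plus the only possible enolate, at C10) is hydroxymethylated by formaldehyde on the face anti to the pseudoaxial C5 side chain (10R, spiro quaternary centre), the new C20 alkoxide expels thiolate from the neighbouring thioester to close the trans-fused δ-lactone, and fluoride/peroxide then converts C–Si into C6–OH with retention, whose 5-exo conjugate addition to the enone can only occur cis and so fixes C3 (S) while closing the oxa-bridge.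

**Step 8**
Reactants: 19 15-deoxo precursor
Product: 21 target CNP0525385.1 (3S,5S,8S,9S,10R,13R), via allylic alcohol 20 (not isolated)
Conditions: SeO2 (0.5 equiv), t-BuOOH (3 equiv), CH2Cl2, rt; then activated MnO2, rt, same flask
Reagents that add atoms: selenium dioxide, O=[Se]=O (the oxygen it delivers to C15 is replenished by tert-butyl hydroperoxide, CC(C)(C)OO)
Why: Selenium dioxide allylic oxidation (ene reaction then [2,3]-sigmatropic shift) attacks the methyl group of the 1,1-disubstituted alkene in preference to the ring methine, and MnO2 oxidises only the resulting primary allylic alcohol to the enal, leaving the tertiary alcohol, ketone, lactone and all stereocentres untouched.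

**Compound list**
1 | 4,4-dimethylcyclohex-2-en-1-one | CC1(C)CCC(=O)C=C1 | starting material
2 | 4,4-dimethylcyclohexa-2,5-dien-1-one | CC1(C)C=CC(=O)C=C1 | intermediate
3 | (chloromethyl)pentamethyldisiloxane | C[Si](C)(C)O[Si](C)(C)CCl | starting material
4 | [(pentamethyldisiloxanyl)methyl]magnesium chloride | C[Si](C)(C)O[Si](C)(C)C[Mg]Cl | intermediate
5 | (R)-4,4-dimethyl-5-[(pentamethyldisiloxanyl)methyl]cyclohex-2-en-1-one | O=C1C=CC(C)(C)[C@H](C[Si](C)(C)O[Si](C)(C)C)C1 | intermediate
6 | cyclohex-2-en-1-one | O=C1C=CCCC1 | starting material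
7 | dichlorodiisopropylsilane | CC(C)[Si](Cl)(Cl)C(C)C | starting material
8 | chloro(cyclohexa-1,5-dien-1-yloxy)diisopropylsilane | CC(C)[Si](Cl)(OC1=CCCC=C1)C(C)C | intermediate
9 | diisopropylsilyl bis-enol ether of 5 (through O on C1, C1=C10 enol) and cyclohex-2-enone (C8=C9 enol) | CC(C)[Si](OC1=CCCC=C1)(OC1=C[C@@H](C[Si](C)(C)O[Si](C)(C)C)C(C)(C)C=C1)C(C)C | intermediate
10 | (5R)-4,4-dimethyl-6-(2-oxocyclohex-3-en-1-yl)-5-[(pentamethyldisiloxanyl)methyl]cyclohex-2-en-1-one, C9 and C10 epimer mixture | O=C1C=CC(C)(C)[C@H](C[Si](C)(C)O[Si](C)(C)C)C1C1CCC=CC1=O | intermediate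
11 | 4,4,5,5-tetramethyl-2-(prop-1-en-2-yl)-1,3,2-dioxaborolane | CC(=C)B1OC(C)(C)C(C)(C)O1 | starting material
12 | (5R,9S,13R)-4,4-dimethyl-6-[2-oxo-4-(prop-1-en-2-yl)cyclohexyl]-5-[(pentamethyldisiloxanyl)methyl]cyclohex-2-en-1-one, C9 and C13 substituents trans, C10 epimers | C=C(C)[C@@H]1CC[C@@H](C2C(=O)C=CC(C)(C)[C@@H]2C[Si](C)(C)O[Si](C)(C)C)C(=O)C1 | intermediate
13 | tris(methylthio)methane | CSC(SC)SC | starting material
14 | tris(methylthio)methyllithium | [Li]C(SC)(SC)SC | intermediate
15 | (5R,8S,9S,13R)-C8 tertiary alcohol of 12 carrying C(SMe)3 on C8 (OH axial, cis to the C9 substituent) | C=C(C)[C@@H]1CC[C@@H](C2C(=O)C=CC(C)(C)[C@@H]2C[Si](C)(C)O[Si](C)(C)C)[C@](O)(C(SC)(SC)SC)C1 | intermediate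
16 | S-methyl (5R,8S,9S,13R)-8-hydroxy-7-thioate: as 15 with C(=O)SMe on C8 | C=C(C)[C@@H]1CC[C@@H](C2C(=O)C=CC(C)(C)[C@@H]2C[Si](C)(C)O[Si](C)(C)C)[C@](O)(C(=O)SC)C1 | intermediate
17 | spiro δ-lactone (C20–O–C7) with ring A enone and C5 CH2SiMe2OSiMe3; configuration as in 19 at C5, C8, C9, C10, C13 | C=C(C)[C@@H]1CC[C@H]2[C@]3(COC(=O)[C@]2(O)C1)C(=O)C=CC(C)(C)[C@@H]3C[Si](C)(C)O[Si](C)(C)C | intermediate
18 | spiro δ-lactone with ring A enone and free C6 hydroxymethyl on C5 (5S,8S,9S,10R,13R) | C=C(C)[C@@H]1CC[C@H]2[C@]3(COC(=O)[C@]2(O)C1)C(=O)C=CC(C)(C)[C@@H]3CO | intermediate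
19 | (3S,5S,8S,9S,10R,13R)-15-deoxo precursor: target skeleton with isopropenyl on C13 | C=C(C)[C@@H]1CC[C@H]2[C@]3(COC(=O)[C@]2(O)C1)C(=O)C[C@@H]1OC[C@H]3C1(C)C | intermediate
20 | (3S,5S,8S,9S,10R,13R)-15-hydroxy compound (allylic alcohol CH2=C(CH2OH)– on C13) | C=C(CO)[C@@H]1CC[C@H]2[C@]3(COC(=O)[C@]2(O)C1)C(=O)C[C@@H]1OC[C@H]3C1(C)C | intermediate
21 | CNP0525385.1 (3S,5S,8S,9S,10R,13R) | C=C(C=O)[C@@H]1CC[C@H]2[C@]3(COC(=O)[C@]2(O)C1)C(=O)C[C@@H]1OC[C@H]3C1(C)C | target

**Step count and risks**
Total: 8 steps, one of which (step 3) is a one-step side branch. Longest linear sequence: 7 steps (1, 2, 4, 5, 6, 7, 8). The three steps most likely to fail are 2, 6 and 7.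

Step 2 may be slow or poorly enantioselective because α-silyl Grignard reagents transfer reluctantly from copper. The fallback sets out from 2 and uses the established racemic addition (3/Mg, CuI 10 mol %, Me3SiCl, THF, −78 °C, then aqueous HCl) to give racemic 4,4-dimethyl-5-[(pentamethyldisiloxanyl)methyl]cyclohex-2-en-1-one F1. The R enantiomer is then separated by preparative chromatography on a chiral stationary phase, which comes back to the route at 5.

Step 6 may fail because the bulky LiC(SMe)3 can enolise the hindered C8 ketone or add 1,4 to the ring A enone. The fallback sets out from 12 and adds the smaller, hard acyl-anion equivalent CH2=C(OMe)Li with CeCl3 (THF, −78 °C), again from the equatorial side, to give the (5R,8S,9S,13R)-8-(1-methoxyvinyl) tertiary alcohol F2. One equivalent of O3 (CH2Cl2/pyridine, −78 °C, then Me2S) cleaves only the electron-rich enol ether and gives the methyl ester analogue of 16 F3. Step 7 is then run on F3 unchanged (methoxide instead of thiolate leaves in the lactonisation), which comes back to the route at 19.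

Step 7 may fail at the hydroxymethylation of the congested C10 enolate, or the peroxide stage may not tolerate the one-flask mixture. The fallback sets out from 16 and replaces the lithium enolate by a Lewis-acid Mukaiyama aldol. TMSOTf/Et3N gives the bis(trimethylsilyl) derivative of 16 (C1–O–SiMe3 dienol ether and C8–O–SiMe3 ether) F4. This is hydroxymethylated with aqueous CH2O/Sc(OTf)3 and lactonised with DBU to give 17, which is now isolated and oxidised separately (KF, KHCO3, H2O2) to come back to the route at 19.

**Further compounds**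
F1 | step 2 | racemic 4,4-dimethyl-5-[(pentamethyldisiloxanyl)methyl]cyclohex-2-en-1-one | O=C1C=CC(C)(C)C(C[Si](C)(C)O[Si](C)(C)C)C1
F2 | step 6 | (5R,8S,9S,13R)-8-(1-methoxyvinyl) tertiary alcohol derived from 12 | C=C(C)[C@@H]1CC[C@@H](C2C(=O)C=CC(C)(C)[C@@H]2C[Si](C)(C)O[Si](C)(C)C)[C@](O)(C(OC)=C)C1
F3 | step 6 | methyl (5R,8S,9S,13R)-8-hydroxy-7-oate, the methyl ester analogue of 16 | C=C(C)[C@@H]1CC[C@@H](C2C(=O)C=CC(C)(C)[C@@H]2C[Si](C)(C)O[Si](C)(C)C)[C@](O)(C(=O)OC)C1
F4 | step 7 | bis(trimethylsilyl) derivative of 16 (C1–O–SiMe3 dienol ether, C8–O–SiMe3 ether) | C=C(C)[C@@H]1CC[C@@H](C2=C(O[Si](C)(C)C)C=CC(C)(C)[C@@H]2C[Si](C)(C)O[Si](C)(C)C)[C@](O[Si](C)(C)C)(C(=O)SC)C1
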